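## Structural features

Kadsurenin D is a bicyclo[3.2.1]oct-3-ene-2,8-dione. A cyclopentanone (C1, C7, C6, C5, C8) and a cyclohexenone (C1, C2, C3, C4, C5, C8) share the bridgeheads C1 and C5 and the bridging ketone C8. The three-carbon bridge is a 2-methoxy enone (C2=O, C3–OMe, C3=C4). The two-carbon bridge carries the 3,4-dimethoxyphenyl group on C7 (exo, on the side of C8) and the methyl group on C6 (endo, under the enone bridge), trans to each other. Four stereocentres, C1, C7, C6 and C5, are contiguous around the five-membered ring, and C5 is an all-carbon quaternary bridgehead that also bears the allyl group. The fragile parts are the methyl enol ether (acid), the non-enolisable C2/C8 1,3-diketone flanking C1 (nucleophilic cleavage), the terminal alkene and the electron-rich arene (electrophiles). The real difficulty is to attach C4 to the quaternary C5 on the face cis to the C6 methyl group, while C1 sits between two carbonyl-level carbons and can never become planar. The key step uses the fact that C5 is the α-carbon of the C8 ketone and C4 is a vinylic carbon of the enone ring, so C4–C5 is an enolate–alkenyl bond, and a chain anchored on C1 can deliver C4 to one face of C5 only.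

## Logic of the disconnections

24 ⇒ 23. No skeletal bond is cut; the C2 ketone is traced back to a carbinol. With C2 as a ketone, C1 would be the acidic methine of a 1,3-diketone in every earlier intermediate, which a bridged closure cannot accommodate. The forward step must be a non-acidic, non-nucleophilic oxidation of an allylic alcohol.

23 ⇒ 22. The O–Si bond is cut. The silyl ether prevents retro-aldol cleavage of the C1–C2 bond under base and comes off under near-neutral fluoride, which the enol ether tolerates. The forward step must keep the liberated alkoxide buffered.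

22 ⇒ 20. The C4–C5 bond is cut, which opens the six-membered ring and removes the quaternary centre. What remains is a monocyclic all-trans cyclopentanone with a bromoalkenyl chain on C1. The forward step must form a tetrasubstituted enolate at C5 and not lose the β-silyloxy group from C1. The bromine must be cis to C2 on the C3=C4 bond, and C–C coupling must win over C–O coupling.

20 ⇒ 18. The C4–Br bond is cut. The vinyl bromide is introduced last among the sensitive groups, so that it never meets the cuprate or stoichiometric palladium. The forward step must brominate the enol ether in the presence of the allyl group and the arene, and place bromine trans to the methoxy group.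

18 ⇒ 15 + 16. The C6–CH3 and C5–allyl bonds are cut together. This removes two stereocentres and leaves a 4,5-disubstituted cyclopentenone. The forward step must add methyl anti to the C7 aryl group and alkylate the resulting C5 enolate before it equilibrates.

15 ⇒ 12. The C5=C6 double bond is removed. Because C1 already carries its side chain, C5 is the only α-methylene, so the regiochemistry of the dehydrogenation is settled by the substitution pattern. The forward step must not epimerise C1 or disturb the enol ether.

12 ⇒ 11. The O–Si bond at C2 is cut. The forward step must silylate a β-hydroxy ketone without retro-aldol cleavage.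

11 ⇒ 9 + 3. The C1–C2 bond is cut by a retro-aldol step. This separates the three-carbon bridge (C2, C3, C4) from the ring. The forward step needs the C1 enolate regiospecifically, which a silyl enol ether left by the conjugate arylation supplies, and 1,2-addition to an enal anti to the C7 aryl group.

9 ⇒ 4 + 5. The C7–aryl bond is cut. This is the only stereocentre set by a chiral catalyst; all others follow from it. The forward step must be an asymmetric conjugate arylation run without a proton source, so that the enolate is captured on oxygen.

3 ⇒ 1. The C3=C4 bond is cut; C4 comes from a one-carbon aldehyde reagent and C2/C3 from the acetal. The forward step is an acetal hydrolysis followed by α-methylenation.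

## Other disconnections considered

Alternative 1: The cut is at C1–C2 and C4–C5 together. The three-carbon bridge is delivered as a 1-alkoxy-2-silyloxyallyl cation to the termini of the cyclopentadienone ketal A2 (1-allyl-5,5-dimethoxy-2-methylcyclopenta-1,3-diene). In the forward step a silyl triflate Lewis acid ionises the chiral mixed acetal A3, and (4+3) cycloaddition gives A1.
- In its favour: two C–C bonds, the six- and seven-membered rings and the quaternary C5 arise in one convergent operation, and the auxiliary on oxygen sets the absolute configuration.
- Against it here: A2 is a 5,5-dialkoxycyclopentadiene that dimerises readily and carries a ketal that the same Lewis acid can ionise. The alkoxy terminus must bond to C1 and the methylene terminus to the fully substituted C5. A1 lacks the aryl group, so a hydroarylation of the trisubstituted C6=C7 bond would have to place aryl exo on C7 and hydrogen on C6 beside the bulky C8 ketal. The oxygen pattern is also transposed (ketone at C3, ether at C2) and needs auxiliary removal, oxidation to the 2,3-dione and O-methylation.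
- Comparison: structurally A1 holds the whole bicycle but not the C7 stereocentre, whereas 22 holds everything except the oxidation level of C2. Mechanistically a cation cycloaddition replaces a metal-mediated enolate coupling. On ring construction and on avoiding strong base next to a β-silyloxy ketone this alternative is the better one. The final diosphenol methylation would be regiochemically unambiguous, which is equal to the chosen plan. On step count after the key step (about six against two) and on control of C6/C7 the chosen plan is ahead.

Alternative 2: The cut is at C6–C7 and at the C5–allyl bond. The cyclopentanone is made from the acyclic dienone A5 by a Nazarov cyclisation, and the oxyallyl cation is intercepted at C5 by allyltrimethylsilane A6 to give A4. In the forward step a chiral bis(oxazoline) complex of divalent copper triflate chelates the β-keto ester, and conrotatory 4π closure sets C6 and C7 trans.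
- In its favour: C5, C6 and C7, including the quaternary carbon, would be set in one catalytic asymmetric step from achiral material, and the trans relation follows from orbital symmetry.
- Against it here: intermolecular capture at the more substituted terminus of the oxyallyl cation competes with proton loss, and enantiocontrol in this catalyst class is substrate-dependent. A4 contains no C3 at all. The six-membered ring would need conversion of the ester into a methoxymethyl ketone, unmasking and oxidation of the C4 oxymethyl group, and an intramolecular aldol condensation, all with C1 as an acidic 1,3-dicarbonyl methine.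
- Comparison: on stereochemical economy this alternative is the better one, since one step does the work of steps 2, 3 and 6 of the chosen plan. It also avoids an enolate allylation. On overall length (roughly thirteen to fourteen steps against ten) and on how directly the bridge is installed, the chosen plan is ahead.

Alternative 3: The cut is at C1–C8 and C5–C8. The bridging carbon comes from nitromethane A9 and the seven-membered ring from the cross-conjugated dienone A8. In the forward step an amidine base promotes conjugate addition at C1 and then intramolecular conjugate addition of the nitronate at C5, giving A7.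
- In its favour: both rings and the one-carbon bridge form in one pot from a cheap reagent without a transition metal, and a Nef reaction would later reveal the C8 ketone.
- Against it here: C8 must end up syn to the C7 aryl group, so the first addition has to occur cis to the vicinal aryl substituent. The other facial mode would require bonding at C5 cis to the C6 methyl group, so neither mode is clearly favoured. The second addition creates a quaternary centre at a β,β-disubstituted enone carbon and is reversible. Enantioenriched A8 is no easier to make than 18. After A7 the C3 ketone is flanked by two methylenes, so oxidation at C2 and not C4 must be selective before dione formation and O-methylation.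
- Comparison: A7 carries the full carbon skeleton, which is equal to 22. The key step is operationally simpler and cheaper, which is better than the chosen plan. Mechanistically it relies on thermodynamic control with no element that dictates the face, whereas the tether in 20 leaves only one face open. It also needs four to five steps after the key step against two.

Key step: step 8

Remark: locants C1–C8 are those of the bicyclo[3.2.1]octane of 24 and are used for the same atoms in every intermediate.

Assumption: the aldol of step 3 is drawn as its anti (1S) carbinol epimer. Any syn epimer would be carried through the same steps, because this carbon becomes the C2 ketone in step 10.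

Assumption: the C5 configuration of 18 and 20 is drawn as allyl trans to methyl; it is erased by enolisation in step 8.

## Route

Step 1
Reactants: 1 1,1,2-trimethoxyethane
Product: 3 2-methoxyprop-2-enal, via methoxyacetaldehyde 2 (not isolated)
Conditions: 2 M aq. HCl (cat.), H2O, 50 °C; then Me2NH·HCl (0.2 equiv), 37% aq. CH2O, 70 °C; CH2Cl2 extraction, distillation over hydroquinone
Reagents that add atoms: water (O); formaldehyde (C=O)
Why: Acid hydrolysis of the dimethyl acetal frees the aldehyde 2, and a Mannich condensation with formaldehyde followed by loss of the amine (α-methylenation of an aldehyde, as used for other 2-alkoxyacroleins) should give 3; no stereocentre is formed.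

Step 2
Reactants: 4 4-bromo-1,2-dimethoxybenzene; 5 cyclopent-2-en-1-one
Product: 9 {[(3R)-3-(3,4-dimethoxyphenyl)cyclopent-1-en-1-yl]oxy}trimethylsilane, via (3,4-dimethoxyphenyl)lithium 6 (not isolated), via (3,4-dimethoxyphenyl)titanium triisopropoxide 7 (not isolated), via titanium enolate 8 (not isolated)
Conditions: 4, n-BuLi, THF, −78 °C; ClTi(OiPr)3, −78 → 20 °C; then 5, [Rh(OH)((R)-BINAP)]2 (3 mol% Rh), THF, 20 °C; then LiOiPr, TMSCl, 20 °C; hexane, filtration
Reagents that add atoms: chlorotrimethylsilane (C[Si](C)(C)Cl)
Why: Bromine–lithium exchange and transmetalation give 7, which should add to 5 in a rhodium-catalysed asymmetric 1,4-addition (the aprotic aryltitanium version of the Hayashi–Miyaura arylation); the (R)-BINAP ligand on monovalent rhodium should give the (R) configuration at C7, as in the (R)-3-arylcyclopentanone series. With no proton source present the titanium enolate 8 survives and is silylated on oxygen, which fixes the enolate regiochemistry at C1.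

Step 3
Reactants: 9 {[(3R)-3-(3,4-dimethoxyphenyl)cyclopent-1-en-1-yl]oxy}trimethylsilane; 3 2-methoxyprop-2-enal
Product: 11 (2R,3R)-3-(3,4-dimethoxyphenyl)-2-[(1S)-1-hydroxy-2-methoxyprop-2-en-1-yl]cyclopentan-1-one, via lithium enolate 10 (not isolated)
Conditions: MeLi, THF, 0 °C; then 3, −78 °C; sat. aq. NH4Cl, −78 °C
Reagents that add atoms: none
Why: Methyllithium cleaves the O–Si bond and regenerates the lithium enolate 10 regiospecifically at C1; kinetic aldol 1,2-addition to 3 should occur on the enolate face anti to the adjacent aryl group, so the side chain is trans to aryl. The Zimmerman–Traxler chair of the ring (E)-enolate favours the anti (1S) carbinol, whose configuration does not matter later.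

Step 4
Reactants: 11 (2R,3R)-3-(3,4-dimethoxyphenyl)-2-[(1S)-1-hydroxy-2-methoxyprop-2-en-1-yl]cyclopentan-1-one
Product: 12 (2R,3R)-2-[(1S)-1-(tert-butyldimethylsilyloxy)-2-methoxyprop-2-en-1-yl]-3-(3,4-dimethoxyphenyl)cyclopentan-1-one
Conditions: TBSOTf, 2,6-lutidine, CH2Cl2, −78 °C
Reagents that add atoms: tert-butyldimethylsilyl trifluoromethanesulfonate (CC(C)(C)[Si](C)(C)OS(=O)(=O)C(F)(F)F)
Why: A silyl triflate with a hindered pyridine base silylates the secondary carbinol at low temperature (standard silylation of an aldol adduct) without ionising the enol ether; the silyl ether shuts off retro-aldol cleavage and holds C2 at the alcohol level.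

Step 5
Reactants: 12 (2R,3R)-2-[(1S)-1-(tert-butyldimethylsilyloxy)-2-methoxyprop-2-en-1-yl]-3-(3,4-dimethoxyphenyl)cyclopentan-1-one
Product: 15 (4R,5R)-5-[(1S)-1-(tert-butyldimethylsilyloxy)-2-methoxyprop-2-en-1-yl]-4-(3,4-dimethoxyphenyl)cyclopent-2-en-1-one, via lithium enolate 13 (not isolated), via trimethylsilyl enol ether 14 (not isolated)
Conditions: LDA, TMSCl (in situ quench), THF, −78 °C; pentane, filtration; then Pd(OAc)2 (1.1 equiv), MeCN, rt
Reagents that add atoms: none
Why: Kinetic deprotonation by the hindered amide should occur at the only α-methylene (C5), the tertiary C1–H being shielded by the aryl and silyloxyalkyl groups, and silylation in situ gives 14. Saegusa oxidation (palladation of the silyl enol ether by Pd(OAc)2, then β-hydride elimination toward C6) installs the C5=C6 enone under neutral conditions that leave C1 and C7 untouched.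

Step 6
Reactants: 15 (4R,5R)-5-[(1S)-1-(tert-butyldimethylsilyloxy)-2-methoxyprop-2-en-1-yl]-4-(3,4-dimethoxyphenyl)cyclopent-2-en-1-one; 16 allyl bromide
Product: 18 (2S,3R,4R,5R)-2-allyl-5-[(1S)-1-(tert-butyldimethylsilyloxy)-2-methoxyprop-2-en-1-yl]-4-(3,4-dimethoxyphenyl)-3-methylcyclopentan-1-one, via lithium enolate 17 (not isolated)
Conditions: Me2CuLi (CuBr·SMe2, MeLi), Et2O, −78 → −40 °C; then HMPA, 16 (excess), THF, −78 → −20 °C
Reagents that add atoms: lithium dimethylcuprate ([Li+].C[Cu-]C)
Why: Conjugate addition of the Gilman cuprate to the cyclopentenone should place the methyl group on C6 anti to the neighbouring C7 aryl group, and the enolate 17, formed regiospecifically at C5, is C-allylated by 16 anti to the new methyl group (three-component conjugate addition–enolate alkylation). The C5 configuration is erased in step 8 and is not critical.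

Step 7
Reactants: 18 (2S,3R,4R,5R)-2-allyl-5-[(1S)-1-(tert-butyldimethylsilyloxy)-2-methoxyprop-2-en-1-yl]-4-(3,4-dimethoxyphenyl)-3-methylcyclopentan-1-one
Product: 20 (2S,3R,4R,5R)-2-allyl-5-[(1S,2E)-3-bromo-1-(tert-butyldimethylsilyloxy)-2-methoxyprop-2-en-1-yl]-4-(3,4-dimethoxyphenyl)-3-methylcyclopentan-1-one, via dibromo ether 19 (not isolated)
Conditions: Br2 (1.0 equiv, slow addition), CH2Cl2, −78 °C; then iPr2NEt, −78 → 0 °C
Reagents that add atoms: bromine (BrBr)
Why: Bromine should add to the electron-rich 1,1-disubstituted enol ether far faster than to the terminal alkene or the dimethoxyarene, giving the α-bromo ether 19, which ionises and loses the acidified proton on C4 under the amine base (bromination–dehydrobromination of an enol ether). In the intermediate oxocarbenium ion the O-methyl group stays syn to C4, so bromine should turn toward C2 and give the (E)-bromide, the geometry the ring closure needs.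

Step 8
Reactants: 20 (2S,3R,4R,5R)-2-allyl-5-[(1S,2E)-3-bromo-1-(tert-butyldimethylsilyloxy)-2-methoxyprop-2-en-1-yl]-4-(3,4-dimethoxyphenyl)-3-methylcyclopentan-1-one
Product: 22 (1R,2S,5S,6R,7R)-5-allyl-2-(tert-butyldimethylsilyloxy)-7-(3,4-dimethoxyphenyl)-3-methoxy-6-methylbicyclo[3.2.1]oct-3-en-8-one, via potassium enolate 21 (not isolated)
Conditions: Pd2(dba)3 (5 mol%), P(tBu)3 (12 mol%), THF, rt; then KOtBu (1.5 equiv, slow addition), 0 °C → rt
Reagents that add atoms: none
Why: Zerovalent palladium bearing P(tBu)3 inserts into the C4–Br bond of 20 to give an (E)-alkenylpalladium bromide; tert-butoxide then forms the potassium enolate 21 at C5, which displaces bromide on palladium, and C–C reductive elimination from the seven-membered C-bound palladium enolate forms C4–C5. The closest known reaction type is the intramolecular palladium-catalysed α-alkenylation of ketone enolates with vinyl halides that gives bridged bicyclic ketones. The six-membered ring C1–C2–C3–C4–C5–C8 closes in a 6-(enolendo) mode onto a vinylic carbon, with both the enolate C5=C8 bond and the C3=C4 bond inside the new ring, which is possible only because bromine is cis to C2. The quaternary centre C5 is set by the tether: the chain on C1 lies on the ring face anti to the C7 aryl group, so C4 can reach C5 only from that face, cis to the C6 methyl group, and the allyl group is pushed to the other face whatever the C5 configuration of 20. The step needs reaction through the C5 enolate and not the C1 enolate, which could only close a four-membered ring but can expel silanolate; for that reason oxidative addition is allowed to occur first and the base is added slowly. It also needs C- over O-alkenylation, which the bulky electron-rich phosphine favours by speeding C–C reductive elimination. The enol ether, the terminal alkene and the silyl ether should be spectators.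

Step 9
Reactants: 22 (1R,2S,5S,6R,7R)-5-allyl-2-(tert-butyldimethylsilyloxy)-7-(3,4-dimethoxyphenyl)-3-methoxy-6-methylbicyclo[3.2.1]oct-3-en-8-one
Product: 23 (1R,2S,5S,6R,7R)-5-allyl-7-(3,4-dimethoxyphenyl)-2-hydroxy-3-methoxy-6-methylbicyclo[3.2.1]oct-3-en-8-one
Conditions: TBAF, AcOH (1:1), THF, 0 °C → rt
Reagents that add atoms: none
Why: Fluoride cleaves the Si–O bond (standard desilylation); acetic acid buffers the alkoxide so that the β-hydroxy ketone should not open by retro-aldol cleavage, and the enol ether is never exposed to strong acid.

Step 10
Reactants: 23 (1R,2S,5S,6R,7R)-5-allyl-7-(3,4-dimethoxyphenyl)-2-hydroxy-3-methoxy-6-methylbicyclo[3.2.1]oct-3-en-8-one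
Product: 24 Kadsurenin D, (1S,5S,6R,7R)-5-allyl-7-(3,4-dimethoxyphenyl)-3-methoxy-6-methylbicyclo[3.2.1]oct-3-ene-2,8-dione
Conditions: Dess–Martin periodinane, NaHCO3, CH2Cl2, 0 °C → rt
Reagents that add atoms: none
Why: The periodinane (pentavalent iodine) oxidises the allylic secondary alcohol to the C2 ketone under buffered, non-aqueous conditions (Dess–Martin oxidation), which spare the enol ether and avoid nucleophiles that could cleave the non-enolisable C2/C8 diketone. The stereocentres are untouched, C1 being a bridgehead that cannot epimerise.

## Compound list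

1 | 1,1,2-trimethoxyethane | COCC(OC)OC | starting material
2 | methoxyacetaldehyde (not isolated) | COCC=O | intermediate
3 | 2-methoxyprop-2-enal (2-methoxyacrolein) | C=C(OC)C=O | intermediate
4 | 4-bromo-1,2-dimethoxybenzene | COc1ccc(Br)cc1OC | starting material
5 | cyclopent-2-en-1-one | O=C1C=CCC1 | starting material
6 | (3,4-dimethoxyphenyl)lithium (not isolated) | [Li]c1ccc(OC)c(OC)c1 | intermediate
7 | (3,4-dimethoxyphenyl)titanium triisopropoxide (not isolated) | CC(C)O[Ti](OC(C)C)(OC(C)C)c1ccc(OC)c(OC)c1 | intermediate
8 | triisopropoxytitanium (3R)-3-(3,4-dimethoxyphenyl)cyclopent-1-en-1-olate (not isolated) | CC(C)O[Ti](OC(C)C)(OC(C)C)OC1=C[C@H](c2ccc(OC)c(OC)c2)CC1 | intermediate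
9 | {[(3R)-3-(3,4-dimethoxyphenyl)cyclopent-1-en-1-yl]oxy}trimethylsilane | C[Si](C)(C)OC1=C[C@H](c2ccc(OC)c(OC)c2)CC1 | intermediate
10 | lithium (3R)-3-(3,4-dimethoxyphenyl)cyclopent-1-en-1-olate (not isolated) | [Li]OC1=C[C@H](c2ccc(OC)c(OC)c2)CC1 | intermediate
11 | (2R,3R)-3-(3,4-dimethoxyphenyl)-2-[(1S)-1-hydroxy-2-methoxyprop-2-en-1-yl]cyclopentan-1-one (side chain trans to aryl) | O=C1[C@@H]([C@H](O)C(OC)=C)[C@H](c2ccc(OC)c(OC)c2)CC1 | intermediate
12 | (2R,3R)-2-[(1S)-1-(tert-butyldimethylsilyloxy)-2-methoxyprop-2-en-1-yl]-3-(3,4-dimethoxyphenyl)cyclopentan-1-one | O=C1[C@@H]([C@H](O[Si](C)(C)C(C)(C)C)C(OC)=C)[C@H](c2ccc(OC)c(OC)c2)CC1 | intermediate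
13 | lithium (4R,5R)-5-[(1S)-1-(tert-butyldimethylsilyloxy)-2-methoxyprop-2-en-1-yl]-4-(3,4-dimethoxyphenyl)cyclopent-1-en-1-olate, the C5 enolate of 12 (not isolated) | [Li]OC1=CC[C@@H](c2ccc(OC)c(OC)c2)[C@@H]1[C@H](O[Si](C)(C)C(C)(C)C)C(OC)=C | intermediate
14 | {[(4R,5R)-5-[(1S)-1-(tert-butyldimethylsilyloxy)-2-methoxyprop-2-en-1-yl]-4-(3,4-dimethoxyphenyl)cyclopent-1-en-1-yl]oxy}trimethylsilane (not isolated) | C[Si](C)(C)OC1=CC[C@@H](c2ccc(OC)c(OC)c2)[C@@H]1[C@H](O[Si](C)(C)C(C)(C)C)C(OC)=C | intermediate
15 | (4R,5R)-5-[(1S)-1-(tert-butyldimethylsilyloxy)-2-methoxyprop-2-en-1-yl]-4-(3,4-dimethoxyphenyl)cyclopent-2-en-1-one | O=C1C=C[C@@H](c2ccc(OC)c(OC)c2)[C@@H]1[C@H](O[Si](C)(C)C(C)(C)C)C(OC)=C | intermediate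
16 | allyl bromide (3-bromoprop-1-ene) | C=CCBr | starting material
17 | lithium (3R,4R,5R)-5-[(1S)-1-(tert-butyldimethylsilyloxy)-2-methoxyprop-2-en-1-yl]-4-(3,4-dimethoxyphenyl)-3-methylcyclopent-1-en-1-olate (not isolated) | [Li]OC1=C[C@H](C)[C@@H](c2ccc(OC)c(OC)c2)[C@@H]1[C@H](O[Si](C)(C)C(C)(C)C)C(OC)=C | intermediate
18 | (2S,3R,4R,5R)-2-allyl-5-[(1S)-1-(tert-butyldimethylsilyloxy)-2-methoxyprop-2-en-1-yl]-4-(3,4-dimethoxyphenyl)-3-methylcyclopentan-1-one (all-trans ring) | C=CC[C@@H]1C(=O)[C@@H]([C@H](O[Si](C)(C)C(C)(C)C)C(OC)=C)[C@H](c2ccc(OC)c(OC)c2)[C@H]1C | intermediate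
19 | 18 with the side chain as 2,3-dibromo-1-(tert-butyldimethylsilyloxy)-2-methoxypropyl, epimers at the bromo ether carbon (not isolated) | C=CC[C@@H]1C(=O)[C@@H]([C@H](O[Si](C)(C)C(C)(C)C)C(Br)(OC)CBr)[C@H](c2ccc(OC)c(OC)c2)[C@H]1C | intermediate
20 | (2S,3R,4R,5R)-2-allyl-5-[(1S,2E)-3-bromo-1-(tert-butyldimethylsilyloxy)-2-methoxyprop-2-en-1-yl]-4-(3,4-dimethoxyphenyl)-3-methylcyclopentan-1-one | C=CC[C@@H]1C(=O)[C@@H]([C@H](O[Si](C)(C)C(C)(C)C)/C(OC)=C\Br)[C@H](c2ccc(OC)c(OC)c2)[C@H]1C | intermediate
21 | potassium (3R,4R,5R)-2-allyl-5-[(1S,2E)-3-bromo-1-(tert-butyldimethylsilyloxy)-2-methoxyprop-2-en-1-yl]-4-(3,4-dimethoxyphenyl)-3-methylcyclopent-1-en-1-olate (not isolated) | [K]OC1=C(CC=C)[C@H](C)[C@@H](c2ccc(OC)c(OC)c2)[C@@H]1[C@H](O[Si](C)(C)C(C)(C)C)/C(OC)=C\Br | intermediate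
22 | (1R,2S,5S,6R,7R)-5-allyl-2-(tert-butyldimethylsilyloxy)-7-(3,4-dimethoxyphenyl)-3-methoxy-6-methylbicyclo[3.2.1]oct-3-en-8-one | C=CC[C@]12C=C(OC)[C@@H](O[Si](C)(C)C(C)(C)C)[C@H](C1=O)[C@H](c1ccc(OC)c(OC)c1)[C@H]2C | intermediate
23 | (1R,2S,5S,6R,7R)-5-allyl-7-(3,4-dimethoxyphenyl)-2-hydroxy-3-methoxy-6-methylbicyclo[3.2.1]oct-3-en-8-one | C=CC[C@]12C=C(OC)[C@@H](O)[C@H](C1=O)[C@H](c1ccc(OC)c(OC)c1)[C@H]2C | intermediate
24 | Kadsurenin D, (1S,5S,6R,7R)-5-allyl-7-(3,4-dimethoxyphenyl)-3-methoxy-6-methylbicyclo[3.2.1]oct-3-ene-2,8-dione | C=CC[C@]12C=C(OC)C(=O)[C@H](C1=O)[C@H](c1ccc(OC)c(OC)c1)[C@H]2C | target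

## Step count and least certain steps

Total: 10 steps. Longest linear sequence: 9 steps (steps 2 to 10, from 4 and 5); step 1 is a one-step branch that joins at step 3.

Step 8 (key step). The most likely failure is β-elimination of silanolate from the C1 enolate. Alkoxide equilibrates both ketone enolates, and coupling at the hindered, tetrasubstituted C5 enolate may be slower than loss of the C2 oxygen; protodebromination is the second risk. Fallback: set out from 20 and deprotonate kinetically with LDA at −78 °C in the presence of TMSCl. The C5–H is less shielded than the C1–H, and at this temperature silylation should outrun elimination. This should give the trimethylsilyl enol ether of 20 across C5=C8, F1. F1 is then coupled without any alkoxide, by palladium catalysis with fluoride activation through a tin enolate (Pd2(dba)3, P(tBu)3, Bu3SnF, toluene, 80 °C), a known mode of coupling silyl enol ethers with aryl and alkenyl bromides. The fallback rejoins the route at 22.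

Step 7. The most likely failure is loss of geometric control, with bromine ending cis to the methoxy group. Proton loss toward C2 would instead give an allylic bromide, and over-bromination of the allyl group is possible if addition is not slow. Any of these would leave a bromide that cannot reach C5. Fallback: set out from 18 and run two bromination–dehydrobromination cycles, so that both geometric isomers converge on the 1,1-dibromo enol ether F2, in which geometry is moot. Stereoselective palladium-catalysed hydrogenolysis of 1,1-dibromoalkenes with tin hydride (Pd(PPh3)4, Bu3SnH, benzene, rt) should then remove the less hindered bromine, the one cis to the methoxy group and trans to the branched C2. The fallback rejoins the route at 20.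

Step 6. The most likely failure is slow C-allylation of the copper-containing enolate. Proton transfer between product and enolate would then lead to double allylation and, through the isomerised C1 enolate, to loss of the silyloxy group. Fallback: set out from 15 and run the cuprate addition with TMSCl present, to isolate the trimethylsilyl enol ether F3 with the enolate regiochemistry locked at C5. A Tsuji allylation of F3 (Pd2(dba)3, PPh3, diallyl carbonate, Bu4N[Ph3SiF2] (cat.), THF, rt) then delivers the allyl group to C5 under neutral conditions. The fallback rejoins the route at 18.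

Step 5. The most likely failure is attack of Pd(OAc)2 on the electron-rich methyl enol ether in competition with the silyl enol ether, or incomplete conversion that leaves divalent palladium to degrade the product. Fallback: set out from 12, form the C5 lithium enolate with LDA at −78 °C and trap it with PhSeCl to give the α-phenylselanyl ketone F4. Oxidation to the selenoxide (30% H2O2, pyridine, CH2Cl2, 0 °C) and syn-elimination can only proceed toward C6. The fallback rejoins the route at 15.

## Further compounds

F1 | step 8 | trimethylsilyl enol ether of 20 across C5=C8 | C=CCC1=C(O[Si](C)(C)C)[C@@H]([C@H](O[Si](C)(C)C(C)(C)C)/C(OC)=C\Br)[C@H](c2ccc(OC)c(OC)c2)[C@H]1C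
F2 | step 7 | (2S,3R,4R,5R)-2-allyl-5-[(1S)-3,3-dibromo-1-(tert-butyldimethylsilyloxy)-2-methoxyprop-2-en-1-yl]-4-(3,4-dimethoxyphenyl)-3-methylcyclopentan-1-one | C=CC[C@@H]1C(=O)[C@@H]([C@H](O[Si](C)(C)C(C)(C)C)C(OC)=C(Br)Br)[C@H](c2ccc(OC)c(OC)c2)[C@H]1C
F3 | step 6 | {[(3R,4R,5R)-5-[(1S)-1-(tert-butyldimethylsilyloxy)-2-methoxyprop-2-en-1-yl]-4-(3,4-dimethoxyphenyl)-3-methylcyclopent-1-en-1-yl]oxy}trimethylsilane | C[Si](C)(C)OC1=C[C@H](C)[C@@H](c2ccc(OC)c(OC)c2)[C@@H]1[C@H](O[Si](C)(C)C(C)(C)C)C(OC)=C
F4 | step 5 | 12 bearing a phenylselanyl group on C5 (epimers at that carbon) | O=C1C([Se]c2ccccc2)C[C@@H](c2ccc(OC)c(OC)c2)[C@@H]1[C@H](O[Si](C)(C)C(C)(C)C)C(OC)=C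
A1 | alternative 1 | 5-allyl-8,8-dimethoxy-6-methyl-2-[(S)-1-phenylethoxy]bicyclo[3.2.1]oct-6-en-3-one | C=CC[C@]12CC(=O)[C@@H](O[C@@H](C)c3ccccc3)[C@H](C1(OC)OC)C=C2C
A2 | alternative 1 | 1-allyl-5,5-dimethoxy-2-methylcyclopenta-1,3-diene | C=CCC1=C(C)C=CC1(OC)OC
A3 | alternative 1 | triethyl({3-methoxy-3-[(1S)-1-phenylethoxy]prop-1-en-2-yl}oxy)silane | C=C(O[Si](CC)(CC)CC)C(OC)O[C@@H](C)c1ccccc1
A4 | alternative 2 | methyl 3-allyl-5-(3,4-dimethoxyphenyl)-3-[(4-methoxybenzyloxy)methyl]-4-methyl-2-oxocyclopentane-1-carboxylate | C=CC[C@]1(COCc2ccc(OC)cc2)C(=O)[C@@H](C(=O)OC)[C@H](c2ccc(OC)c(OC)c2)[C@H]1C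
A5 | alternative 2 | methyl (2Z,4E)-2-[(3,4-dimethoxyphenyl)methylidene]-4-[(4-methoxybenzyloxy)methyl]-3-oxohex-4-enoate | COC(=O)/C(=C\c1ccc(OC)c(OC)c1)C(=O)/C(COCc1ccc(OC)cc1)=C/C
A6 | alternative 2 | allyltrimethylsilane | C=CC[Si](C)(C)C
A7 | alternative 3 | 5-allyl-7-(3,4-dimethoxyphenyl)-6-methyl-8-nitrobicyclo[3.2.1]octan-3-one | C=CC[C@]12CC(=O)C[C@H]([C@@H]1[N+](=O)[O-])[C@H](c1ccc(OC)c(OC)c1)[C@H]2C
A8 | alternative 3 | 3-allyl-5-(3,4-dimethoxyphenyl)-4-methylcyclohepta-2,6-dien-1-one (4,5-trans) | O=C1C=C(CC=C)[C@H](C)[C@@H](c2ccc(OC)c(OC)c2)C=C1
A9 | alternative 3 | nitromethane | C[N+](=O)[O-]
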